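The plan hinges on disconnecting O1–C5 of the γ-butyrolactone ring (O1, C2 carbonyl, C3 carbinol, C4, C5). The feature exploited lies at C4. Its two methylene substituents, ring carbon C5 (bonded to O1) and benzylic C7' (bonded to the second arene), are both one-carbon branches, so they can originate from the two like methylenes of a 3-substituted oxetane. The precursor is an enantiopure α-hydroxy acid whose carbinol carbon C3 holds the O-benzylvanillyl group and an oxetan-3-yl ring. A chiral phosphoric acid lets the carboxyl group attack only one methylene. This single event forms O1–C5, builds the lactone, creates C4 under control of C3, and unmasks the other methylene as CH2OH for later arylation.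

Key step: step 5

Numbering: O1, C2 (C=O), C3 (carbinol), C4, C5 in the lactone; C7 is the benzylic carbon on C3 and C7' the benzylic carbon on C4.

It cannot be predicted which amine enantiomer gives the less soluble salt with the (S)-acid, or which TRIP enantiomer is matched, so neither is assigned in advance; for the salt pair, one of the two amine enantiomers must by symmetry deliver the (S)-acid.

Stereochemical bookkeeping: the target is (3S,4S), with the C3 hydroxyl cis to the C4 benzyl group (the two benzyl groups are trans). Compound 10 is S, and 11, 12 and 15 are all (3S,4S). At C4 the ranking C3 > C5 > CH2OH or CH2Ar becomes CH2Br > C3 > C5 in 12, a cyclic shift that leaves the descriptor unchanged.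

Design notes:
- The oxetane acid is prone to lactonise by itself. It is therefore kept as a crystalline ammonium salt and set free only in the flask of the key step.
- The C3 hydroxyl stays free, because it is the small group that steers the closure.
- The alkyl and aryl partners of the coupling are both bromides, so their reactivities are matched. Zn is the terminal reductant.

TRIP = 3,3'-bis(2,4,6-triisopropylphenyl)-1,1'-binaphthalene-2,2'-diyl hydrogen phosphate.

Step 1
Reactants: 1 4-(benzyloxy)-3-methoxybenzyl alcohol
Product: 2 4-(benzyloxy)-3-methoxybenzyl bromide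
Conditions: PBr3 (0.4 equiv), Et2O, 0 °C
Reagents that add atoms: phosphorus tribromide, BrP(Br)Br
Why: Bromination of an electron-rich benzylic alcohol through its phosphite ester (nucleophilic substitution with PBr3) is fast at 0 °C and leaves the aryl benzyl and methyl ethers untouched.

Step 2
Reactants: 3 methyl 2-(oxetan-3-yl)acetate; 2 4-(benzyloxy)-3-methoxybenzyl bromide
Product: 5 methyl (±)-3-[4-(benzyloxy)-3-methoxyphenyl]-2-(oxetan-3-yl)propanoate, via lithium enolate 4 (not isolated)
Conditions: LiN(iPr)2 (1.1 equiv), THF, −78 °C; then 2, −78 to −20 °C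
Reagents that add atoms: none
Why: Ester enolate alkylation (SN2) with a reactive benzylic bromide should be clean because the oxetane offers no leaving group β to the enolate and tolerates amide bases at low temperature, and the new centre is racemic and is planarised again in step 3.

Step 3
Reactants: 5 methyl (±)-3-[4-(benzyloxy)-3-methoxyphenyl]-2-(oxetan-3-yl)propanoate
Product: 7 methyl (±)-3-[4-(benzyloxy)-3-methoxyphenyl]-2-hydroxy-2-(oxetan-3-yl)propanoate, via potassium enolate 6 (not isolated)
Conditions: KN(SiMe3)2 (1.3 equiv), THF, −78 °C; 3-phenyl-2-(phenylsulfonyl)oxaziridine (1.5 equiv), −78 °C; AcOH quench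
Reagents that add atoms: 3-phenyl-2-(phenylsulfonyl)-1,2-oxaziridine, O=S(=O)(c1ccccc1)N1OC1c1ccccc1
Why: In the Davis oxidation the fully substituted potassium enolate attacks the electrophilic oxaziridine oxygen to give the tertiary α-hydroxy ester, with C3 formed as a racemate that step 4 resolves.

Step 4
Reactants: 7 methyl (±)-3-[4-(benzyloxy)-3-methoxyphenyl]-2-hydroxy-2-(oxetan-3-yl)propanoate
Product: 9 1-phenylethylammonium (S)-3-[4-(benzyloxy)-3-methoxyphenyl]-2-hydroxy-2-(oxetan-3-yl)propanoate, via racemic acid 8 (not isolated)
Conditions: LiOH·H2O, THF/H2O, rt; aq. HCl to pH 3, 0 °C, extract into EtOAc; 1-phenylethylamine (0.5 equiv, enantiomer chosen to precipitate the (S)-acid), EtOAc/heptane, crystallise and recrystallise below 50 °C to constant ee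
Reagents that add atoms: lithium hydroxide, [Li+].[OH-]; 1-phenylethylamine, CC(N)c1ccccc1
Why: Saponification leaves the base-stable oxetane intact, and classical resolution through diastereomeric ammonium salts (half-equivalent method) then selects the S configuration at C3, which single-crystal diffraction of 9 verifies against the known amine centre, while the salt keeps the carboxyl group deprotonated so that the self-lactonising acid can be stored.

Step 5
Reactants: 9 1-phenylethylammonium (S)-3-[4-(benzyloxy)-3-methoxyphenyl]-2-hydroxy-2-(oxetan-3-yl)propanoate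
Product: 11 (3S,4S)-3-[4-(benzyloxy)-3-methoxybenzyl]-3-hydroxy-4-(hydroxymethyl)dihydrofuran-2(3H)-one, via free (S)-acid 10 (not isolated)
Conditions: aq. KHSO4/CH2Cl2, 0 °C, separate, dry (Na2SO4); TRIP (10 mol %, matched enantiomer), CH2Cl2/PhMe (0.02 M), 25–40 °C
Reagents that add atoms: none
Why: Once the cold acid wash has released 10, the phosphoric acid works bifunctionally, its P–OH hydrogen-bonding to (and finally protonating) the oxetane oxygen while its P=O takes up the carboxyl proton, so that the carboxyl oxygen displaces the ring oxygen from one oxetane CH2 in a strain-releasing SN2 event. The closest known reactions are Brønsted-acid-catalysed desymmetrising openings of 3-substituted oxetanes by tethered oxygen nucleophiles and the isomerisation of oxetane carboxylic acids to hydroxymethyl lactones. The only ring formed, the γ-lactone O1–C2–C3–C4–C5, closes in the 5-exo-tet mode through the new O1–C5 bond, helped by the fully substituted C3 (gem-disubstituent effect). C4 becomes a stereocentre according to which methylene is attacked: the resident C3 centre places the unattacked arm, still tied to the leaving oxygen, on the face of the small C3 hydroxyl (which can also hydrogen-bond to that oxygen) rather than next to the C3 benzyl group, which gives hydroxymethyl cis to hydroxyl, that is 4S, and the matched catalyst enantiomer adds to this bias. The selectivity needed is therefore diastereotopic-group selection plus chemoselectivity, the latter secured by the substrate because the C3 hydroxyl could only exchange one four-membered ether for another, Friedel–Crafts attack by the arene would need a six-membered closure from a far weaker nucleophile, and dilution holds back intermolecular opening. As C3 is already fixed, uncatalysed self-opening can cost only diastereomeric purity and never enantiomeric purity, and 11 is brominated without delay because acyl transfer between its two CH2O arms would invert C4.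

Step 6
Reactants: 11 (3S,4S)-3-[4-(benzyloxy)-3-methoxybenzyl]-3-hydroxy-4-(hydroxymethyl)dihydrofuran-2(3H)-one
Product: 12 (3S,4S)-3-[4-(benzyloxy)-3-methoxybenzyl]-4-(bromomethyl)-3-hydroxydihydrofuran-2(3H)-one
Conditions: CBr4, PPh3, CH2Cl2, 0 °C
Reagents that add atoms: carbon tetrabromide, BrC(Br)(Br)Br
Why: In the Appel reaction only the primary alcohol forms an oxyphosphonium salt that bromide displaces under near-neutral conditions, the hindered tertiary C3 hydroxyl stays free, no bond to C3 or C4 is touched, and removal of the free hydroxymethyl group shuts off translactonisation so that C4 is locked.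

Step 7
Reactants: 13 4-bromo-2-methoxyphenol
Product: 14 1-(benzyloxy)-4-bromo-2-methoxybenzene
Conditions: BnBr, K2CO3, DMF, rt
Reagents that add atoms: benzyl bromide, BrCc1ccccc1
Why: Williamson ether synthesis on a phenoxide with a primary benzylic halide is reliable and leaves the aryl bromide untouched.

Step 8
Reactants: 12 (3S,4S)-3-[4-(benzyloxy)-3-methoxybenzyl]-4-(bromomethyl)-3-hydroxydihydrofuran-2(3H)-one; 14 1-(benzyloxy)-4-bromo-2-methoxybenzene (1.5 equiv)
Product: 15 (3S,4S)-3,4-bis[4-(benzyloxy)-3-methoxybenzyl]-3-hydroxydihydrofuran-2(3H)-one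
Conditions: NiBr2·glyme (10 mol %), 4,4'-di-tert-butyl-2,2'-bipyridine (10 mol %), NaI (25 mol %), Zn dust (2 equiv), DMA, 60 °C
Reagents that add atoms: none
Why: In this nickel-catalysed reductive cross-electrophile coupling the aryl bromide adds to zerovalent nickel, the primary C7' radical released from the alkyl bromide (fed slowly through catalytic iodide exchange) is captured and reductive elimination forms the C7'–aryl bond, free hydroxyl, lactone and benzyl ether groups are tolerated because no basic organometallic is present, and the radical sits on C7' and not on a stereocentre, so C3 and C4 are kept.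

Step 9
Reactants: 15 (3S,4S)-3,4-bis[4-(benzyloxy)-3-methoxybenzyl]-3-hydroxydihydrofuran-2(3H)-one
Product: 16 (3S,4S)-3-hydroxy-3,4-bis(4-hydroxy-3-methoxybenzyl)dihydrofuran-2(3H)-one (nortrachelogenin, 3S,4S enantiomer)
Conditions: H2 (1 atm), Pd/C (10 wt %), EtOAc/EtOH, rt
Reagents that add atoms: none
Why: Catalytic hydrogenolysis cleaves both aryl benzyl ethers in one operation, while the C3 hydroxyl is homobenzylic and not benzylic, so it, the lactone and both stereocentres remain.

Compound list
1 | 4-(benzyloxy)-3-methoxybenzyl alcohol | COc1cc(CO)ccc1OCc1ccccc1 | starting material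
2 | 4-(benzyloxy)-3-methoxybenzyl bromide | COc1cc(CBr)ccc1OCc1ccccc1 | intermediate
3 | methyl 2-(oxetan-3-yl)acetate | COC(=O)CC1COC1 | starting material
4 | lithium enolate of 3 (lithium 1-methoxy-2-(oxetan-3-yl)ethen-1-olate) | COC([O-])=CC1COC1.[Li+] | intermediate
5 | methyl (±)-3-[4-(benzyloxy)-3-methoxyphenyl]-2-(oxetan-3-yl)propanoate | COC(=O)C(Cc1ccc(OCc2ccccc2)c(OC)c1)C1COC1 | intermediate
6 | potassium enolate of 5 | COC([O-])=C(Cc1ccc(OCc2ccccc2)c(OC)c1)C1COC1.[K+] | intermediate
7 | methyl (±)-3-[4-(benzyloxy)-3-methoxyphenyl]-2-hydroxy-2-(oxetan-3-yl)propanoate | COC(=O)C(O)(Cc1ccc(OCc2ccccc2)c(OC)c1)C1COC1 | intermediate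
8 | (±)-3-[4-(benzyloxy)-3-methoxyphenyl]-2-hydroxy-2-(oxetan-3-yl)propanoic acid | OC(=O)C(O)(Cc1ccc(OCc2ccccc2)c(OC)c1)C1COC1 | intermediate
9 | 1-phenylethylammonium (S)-3-[4-(benzyloxy)-3-methoxyphenyl]-2-hydroxy-2-(oxetan-3-yl)propanoate (one amine enantiomer; the SMILES here and in step 4 omit its configuration) | [O-]C(=O)[C@](O)(Cc1ccc(OCc2ccccc2)c(OC)c1)C1COC1.CC([NH3+])c1ccccc1 | intermediate
10 | (S)-3-[4-(benzyloxy)-3-methoxyphenyl]-2-hydroxy-2-(oxetan-3-yl)propanoic acid | OC(=O)[C@](O)(Cc1ccc(OCc2ccccc2)c(OC)c1)C1COC1 | intermediate
11 | (3S,4S)-3-[4-(benzyloxy)-3-methoxybenzyl]-3-hydroxy-4-(hydroxymethyl)dihydrofuran-2(3H)-one | OC[C@H]1COC(=O)[C@]1(O)Cc1ccc(OCc2ccccc2)c(OC)c1 | intermediate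
12 | (3S,4S)-3-[4-(benzyloxy)-3-methoxybenzyl]-4-(bromomethyl)-3-hydroxydihydrofuran-2(3H)-one | BrC[C@H]1COC(=O)[C@]1(O)Cc1ccc(OCc2ccccc2)c(OC)c1 | intermediate
13 | 4-bromo-2-methoxyphenol | COc1cc(Br)ccc1O | starting material
14 | 1-(benzyloxy)-4-bromo-2-methoxybenzene | COc1cc(Br)ccc1OCc1ccccc1 | intermediate
15 | (3S,4S)-3,4-bis[4-(benzyloxy)-3-methoxybenzyl]-3-hydroxydihydrofuran-2(3H)-one | COc1cc(C[C@H]2COC(=O)[C@]2(O)Cc2ccc(OCc3ccccc3)c(OC)c2)ccc1OCc1ccccc1 | intermediate
16 | (3S,4S)-3-hydroxy-3,4-bis(4-hydroxy-3-methoxybenzyl)dihydrofuran-2(3H)-one | COc1cc(C[C@H]2COC(=O)[C@]2(O)Cc2ccc(O)c(OC)c2)ccc1O | target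

Total step count: 9
Longest linear sequence: 8 steps (1, 2, 3, 4, 5, 6, 8, 9)

Steps most likely to fail

Step 5. The catalyst may discriminate too weakly between the two diastereotopic oxetane methylenes, or catalysis may be so slow that unselective self-opening dominates. The fallback runs from 10 back to 11 and replaces kinetic selection by thermodynamic control. Compound 10 is isomerised with an achiral acid (diphenyl phosphate, 5 mol %, PhMe, 40 °C) to 11 mixed with its C4 epimer (3S,4R)-3-[4-(benzyloxy)-3-methoxybenzyl]-3-hydroxy-4-(hydroxymethyl)dihydrofuran-2(3H)-one F1. Catalytic DBU in THF then equilibrates the pair by translactonisation: the acyl group moves from O1 to the free hydroxymethyl oxygen, the two arms of C4 swap roles, and only C4 inverts. The isomer with hydroxymethyl trans to the bulky C3 benzyl group, 11, should be favoured. It is separated by chromatography, and recovered epimer is put through the equilibration again.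

Step 4. The diastereomeric salts may oil out or co-crystallise, so that enrichment stalls. The fallback runs from 7 back to 10 and separates the enantiomers of the neutral ester instead. Preparative chiral chromatography (supercritical CO2/MeOH on an amylose tris(3,5-dimethylphenylcarbamate) phase) gives methyl (S)-3-[4-(benzyloxy)-3-methoxyphenyl]-2-hydroxy-2-(oxetan-3-yl)propanoate F2. Its configuration is assigned later by anomalous-dispersion diffraction on bromide 12. LiOH in THF/H2O, cold acidification and extraction into CH2Cl2 then give the solution of 10 that enters step 5 at the point of catalyst addition.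

Step 8. Reduction, dimerisation or β-hydride elimination of the alkyl partner may outrun its capture, because the electron-rich aryl bromide adds slowly to nickel. The fallback runs from 12 back to 15 and uses a preformed organometallic with palladium (Negishi coupling). The C3 hydroxyl is capped (Et3SiOTf, 2,6-lutidine, CH2Cl2, 0 °C) to give (3S,4S)-3-[4-(benzyloxy)-3-methoxybenzyl]-4-(bromomethyl)-3-[(triethylsilyl)oxy]dihydrofuran-2(3H)-one F3. Zinc insertion (Zn dust, LiCl, THF, 50 °C) gives {(3S,4S)-4-[4-(benzyloxy)-3-methoxybenzyl]-5-oxo-4-[(triethylsilyl)oxy]tetrahydrofuran-3-yl}methylzinc bromide F4. Coupling with 14 under Pd(OAc)2/SPhos in THF gives (3S,4S)-3,4-bis[4-(benzyloxy)-3-methoxybenzyl]-3-[(triethylsilyl)oxy]dihydrofuran-2(3H)-one F5. Bu4NF buffered with AcOH then removes the silyl group and gives 15.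

Further compounds
F1 | step 5 | (3S,4R)-3-[4-(benzyloxy)-3-methoxybenzyl]-3-hydroxy-4-(hydroxymethyl)dihydrofuran-2(3H)-one | OC[C@@H]1COC(=O)[C@]1(O)Cc1ccc(OCc2ccccc2)c(OC)c1
F2 | step 4 | methyl (S)-3-[4-(benzyloxy)-3-methoxyphenyl]-2-hydroxy-2-(oxetan-3-yl)propanoate | COC(=O)[C@](O)(Cc1ccc(OCc2ccccc2)c(OC)c1)C1COC1
F3 | step 8 | (3S,4S)-3-[4-(benzyloxy)-3-methoxybenzyl]-4-(bromomethyl)-3-[(triethylsilyl)oxy]dihydrofuran-2(3H)-one | BrC[C@H]1COC(=O)[C@]1(O[Si](CC)(CC)CC)Cc1ccc(OCc2ccccc2)c(OC)c1
F4 | step 8 | {(3S,4S)-4-[4-(benzyloxy)-3-methoxybenzyl]-5-oxo-4-[(triethylsilyl)oxy]tetrahydrofuran-3-yl}methylzinc bromide | Br[Zn]C[C@H]1COC(=O)[C@]1(O[Si](CC)(CC)CC)Cc1ccc(OCc2ccccc2)c(OC)c1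
F5 | step 8 | (3S,4S)-3,4-bis[4-(benzyloxy)-3-methoxybenzyl]-3-[(triethylsilyl)oxy]dihydrofuran-2(3H)-one | COc1cc(C[C@H]2COC(=O)[C@]2(O[Si](CC)(CC)CC)Cc2ccc(OCc3ccccc3)c(OC)c2)ccc1OCc1ccccc1
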